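**Plan**

1. Retrosynthesis, in order: (a) the C6 prenyl group goes back to a 7‑O‑(2‑methylbut‑3‑en‑2‑yl) ether (aromatic Claisen); (b) the C8–C(=O) bond is cut to coumarin‑8‑carbaldehyde 21 and alkenyl iodide 14 (Nozaki–Hiyama–Kishi coupling, then oxidation); (c) in the cyclohexene (C1 carbonyl‑bearing, C5 methyl, C6 hydroxyethyl) the bonds C2–C3 and C4–C5 are cut together ([4+2]) and C6–C1' with them (allylboration).
2. Enabling feature: the C1=C2 alkene lies next to C6, which carries the carbinol carbon C1'. This homoallylic alcohol is the imprint of an allylboration with allylic shift, and the cyclic allylboronate it needs (boron on C2, alkene C1=C6) is the Diels–Alder adduct of a 1‑boryl diene C2=C1–C6=C5 with a two‑carbon partner C3–C4. A second boron on C1 is the handle for the later C8–C(=O) union.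
3. Forward order: enyne diboration; one‑pot cycloaddition (phenyl vinyl sulfone as ethylene equivalent) and allylboration (acetaldehyde) to build the carbocycle; removal of the sulfonyl group; boron‑to‑iodine exchange. The coumarin is made separately by Pechmann condensation on a symmetric resorcinol aldehyde, the fragments are joined, and the prenyl group is delivered last.
4. Stereochemistry: C5/C6 cis comes from the suprafacial cycloaddition of the (E,E)‑diene and the boron‑directed chair allylboration in the same pot. Absolute configuration comes from a lipase kinetic resolution of the methyl carbinol. C1' is then reset by oxidation and reagent‑controlled CBS reduction, because the allylboration gives the C1' epimer.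

Key step: step 2

Remark: (E)‑pent‑3‑en‑1‑yne is taken as a purchasable, volatile acetylene; any (Z) isomer is harmless, because the derived (3Z)‑diene cannot reach the s‑cis conformation and stays out of step 2. Compounds 6–10 are racemic and their SMILES show the enantiomer that is carried on.

**Route**

Step 1
Reactants: 1 (E)‑pent‑3‑en‑1‑yne; 2 bis(pinacolato)diboron
Product: 3 2,2'‑[(1E,3E)‑penta‑1,3‑diene‑1,2‑diyl]bis(4,4,5,5‑tetramethyl‑1,3,2‑dioxaborolane)
Conditions: Pt(PPh3)4 (3 mol %), DMF, 80 °C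
Reagents that add atoms: none
Why: Platinum‑catalysed alkyne diboration (oxidative addition of B–B to zerovalent platinum, syn insertion, reductive elimination) adds both borons cis across the triple bond much faster than across the conjugated alkene, so the C1 boron ends trans to the propenyl arm, the "outside" position needed for cycloaddition.

Step 2
Reactants: 3 the diboryl diene; 4 phenyl vinyl sulfone; 5 acetaldehyde
Product: 8 rac‑(1R)‑1‑[(1R,5R,6S)‑6‑methyl‑5‑(phenylsulfonyl)‑2‑(4,4,5,5‑tetramethyl‑1,3,2‑dioxaborolan‑2‑yl)cyclohex‑2‑en‑1‑yl]ethan‑1‑ol (accompanied by its 5‑epimer), via allylboronate cycloadduct 6 (not isolated), via O‑boryl homoallylic ether 7 (not isolated)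
Conditions: PhMe, BHT (cat.), 120 °C, sealed tube; then MeCHO (5 equiv), 23 → 40 °C; aq. NaHCO3
Reagents that add atoms: none
Why: A thermal [π4s+π2s] Diels–Alder reaction of diene 3 with the electron‑poor alkene 4 closes the six‑membered carbocycle by concerted suprafacial cycloaddition, forming the C2–C3 and C4–C5 bonds of the later cyclohexene at once; the α‑chiral allylboronate 6 then adds to acetaldehyde through a closed chair‑like six‑membered transition state, which forms C6–C1' and moves the alkene to C1=C2. The closest known reaction type is the three‑component tandem Diels–Alder/allylboration of 1‑boryl‑1,3‑dienes, together with the aldehyde allylation of 2‑boryl allylboronates. The C5 methyl centre and the boron‑bearing carbon are set cis by the (1E,3E) diene geometry (both groups "outside"); C6 is set by delivery of the aldehyde on the ring face that carried boron, hence cis to the methyl group; C1' is set by the chair with the aldehyde methyl equatorial, which gives the (1'R*) carbinol, the C1' epimer of the target series (corrected in steps 7 and 8); the sulfonyl‑bearing carbon is transient. Regioselectivity is needed only to keep the sulfonyl group off the allylic carbon and is secured by the "ortho"‑directing methyl terminus and the "para"‑directing 2‑boryl group, which both place it next to C5. Chemoselectivity rests on three facts: only the allylic boron can allylate (the alkenyl boron at C1 is kept for step 4), diene 3 does not react with the aldehyde, and the aldehyde is added only after the cycloaddition. The product is racemic at this stage.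

Step 3
Reactants: 8 the sulfonyl hydroxy boronate
Product: 9 rac‑(1R)‑1‑[(1R,6R)‑6‑methyl‑2‑(4,4,5,5‑tetramethyl‑1,3,2‑dioxaborolan‑2‑yl)cyclohex‑2‑en‑1‑yl]ethan‑1‑ol
Conditions: Na(Hg) (6 % Na), Na2HPO4, MeOH/THF, −20 → 0 °C
Reagents that add atoms: none
Why: Reductive desulfonylation by electron transfer cleaves the C–S bond of the homoallylic alkyl sulfone without touching the alkenylboronate, so the sulfone has served as an ethylene equivalent and both sulfonyl epimers converge (the C6 descriptor changes from S to R by priority only).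

Step 4
Reactants: 9 the hydroxy alkenylboronate
Product: 10 rac‑(1R)‑1‑[(1S,6R)‑2‑iodo‑6‑methylcyclohex‑2‑en‑1‑yl]ethan‑1‑ol
Conditions: NaI, TsN(Cl)Na (chloramine‑T), THF/H2O, 0 °C
Reagents that add atoms: sodium iodide, [Na+].[I-]
Why: Electrophilic ipso‑iododeboronation by I+ generated in situ replaces boron with retention (the only option in the ring) under near‑neutral conditions that leave the methyl carbinol alone (the C1 descriptor changes by priority only).

Step 5
Reactants: 10 the racemic iodo alcohol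
Product: 11 (1R)‑1‑[(1S,6R)‑2‑iodo‑6‑methylcyclohex‑2‑en‑1‑yl]ethyl acetate
Conditions: immobilised Candida antarctica lipase B, vinyl acetate, MTBE, 30 °C, stopped near half conversion
Reagents that add atoms: vinyl acetate, CC(=O)OC=C
Why: Lipase‑catalysed kinetic resolution by transesterification should acylate the (1R)‑methyl carbinol (ring as large, methyl as small substituent) and leave the (1S) enantiomer of 10, which is removed by chromatography; since the ring centres are locked to the carbinol centre, this fixes their absolute configuration.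

Step 6
Reactants: 11 the acetate
Product: 12 (1R)‑1‑[(1S,6R)‑2‑iodo‑6‑methylcyclohex‑2‑en‑1‑yl]ethan‑1‑ol (single enantiomer)
Conditions: K2CO3 (cat.), MeOH, 23 °C
Reagents that add atoms: none
Why: Base‑catalysed transesterification (methanolysis) frees the alcohol without affecting the alkenyl iodide or any stereocentre.

Step 7
Reactants: 12 the resolved alcohol
Product: 13 1‑[(1S,6R)‑2‑iodo‑6‑methylcyclohex‑2‑en‑1‑yl]ethan‑1‑one
Conditions: Dess–Martin periodinane, NaHCO3, CH2Cl2, 0 °C; used at once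
Reagents that add atoms: none
Why: Dess–Martin oxidation under buffered, non‑basic conditions erases the wrongly configured C1' centre without epimerising the adjacent allylic α‑stereocentre.

Step 8
Reactants: 13 the methyl ketone
Product: 14 (1S)‑1‑[(1S,6R)‑2‑iodo‑6‑methylcyclohex‑2‑en‑1‑yl]ethan‑1‑ol
Conditions: (R)‑2‑methyl‑CBS‑oxazaborolidine (20 mol %), BH3·SMe2, THF, −30 °C; MeOH quench
Reagents that add atoms: none
Why: Corey–Bakshi–Shibata reduction with the (R)‑catalyst delivers hydride to the face that gives the (S)‑carbinol (methyl small, ring large), a sense that 1,2‑induction (attack anti to the iodoalkenyl carbon) should reinforce, so C1' is set under reagent control.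

Step 9
Reactants: 15 2,4,6‑trihydroxybenzaldehyde
Product: 16 2,6‑dihydroxy‑4‑methoxybenzaldehyde
Conditions: MeI (1.05 equiv), K2CO3 (1.0 equiv), acetone, 23 °C
Reagents that add atoms: iodomethane, CI
Why: Williamson O‑methylation with one equivalent of base should select the 4‑hydroxyl, the most acidic phenol and the only one not hydrogen‑bonded to the aldehyde.

Step 10
Reactants: 16 2,6‑dihydroxy‑4‑methoxybenzaldehyde; 17 ethyl 2‑methyl‑3‑oxobutanoate
Product: 18 7‑hydroxy‑5‑methoxy‑3,4‑dimethyl‑2‑oxo‑2H‑chromene‑8‑carbaldehyde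
Conditions: CF3CO2H, 60 °C
Reagents that add atoms: none
Why: Pechmann condensation (ring hydroxyalkylation at the carbon between OH and OMe, lactonisation, dehydration); the mirror symmetry of 16 makes both possible sites identical, so only this isomer can form, and the α‑methyl group of 17 shuts off Knoevenagel condensation with the aldehyde.

Step 11
Reactants: 18 the coumarin aldehyde; 19 3‑chloro‑3‑methylbut‑1‑yne
Product: 20 5‑methoxy‑3,4‑dimethyl‑7‑[(2‑methylbut‑3‑yn‑2‑yl)oxy]‑2‑oxo‑2H‑chromene‑8‑carbaldehyde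
Conditions: K2CO3, KI (cat.), CuI (cat.), DMF, 45 °C
Reagents that add atoms: none
Why: Copper‑catalysed O‑propargylation of the phenoxide by the tertiary propargylic chloride (through a copper acetylide/allenylidene‑type electrophile) forms the tertiary aryl ether that direct SN2 alkylation cannot.

Step 12
Reactants: 20 the propargyl ether
Product: 21 5‑methoxy‑3,4‑dimethyl‑7‑[(2‑methylbut‑3‑en‑2‑yl)oxy]‑2‑oxo‑2H‑chromene‑8‑carbaldehyde
Conditions: H2 (1 atm), Pd/CaCO3 poisoned with Pb(OAc)2, quinoline, EtOAc, 23 °C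
Reagents that add atoms: none
Why: Lindlar‑type semihydrogenation stops at the terminal alkene and spares the aldehyde and the tetrasubstituted pyranone alkene.

Step 13
Reactants: 14 the alkenyl iodide; 21 the coumarin aldehyde
Product: 22 8‑{hydroxy[(5R,6R)‑6‑[(1S)‑1‑hydroxyethyl]‑5‑methylcyclohex‑1‑en‑1‑yl]methyl}‑5‑methoxy‑3,4‑dimethyl‑7‑[(2‑methylbut‑3‑en‑2‑yl)oxy]‑2H‑chromen‑2‑one (both epimers at the new carbinol)
Conditions: CrCl2 (5 equiv), NiCl2 (2 mol %), DMF/THF, 23 °C; neutral work‑up, taken on crude or over Et3N‑washed silica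
Reagents that add atoms: none
Why: Nozaki–Hiyama–Kishi coupling: zerovalent nickel formed in situ inserts into the C–I bond and transmetalation gives an alkenyl species of trivalent chromium that adds only to the aldehyde, tolerating the free alcohol, the lactone and the allyl aryl ether; the new carbinol centre is destroyed in step 14.

Step 14
Reactants: 22 the diol
Product: 23 8‑{[(5R,6R)‑6‑[(1S)‑1‑hydroxyethyl]‑5‑methylcyclohex‑1‑en‑1‑yl]carbonyl}‑5‑methoxy‑3,4‑dimethyl‑7‑[(2‑methylbut‑3‑en‑2‑yl)oxy]‑2H‑chromen‑2‑one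
Conditions: activated MnO2 (excess), CH2Cl2, 23 °C
Reagents that add atoms: none
Why: MnO2 should oxidise only the doubly activated (allylic and benzylic) alcohol and leave the isolated secondary carbinol, giving the aryl enone without protecting groups.

Step 15
Reactants: 23 the aryl enone ether
Product: 24 7‑hydroxy‑8‑{[(5R,6R)‑6‑[(1S)‑1‑hydroxyethyl]‑5‑methylcyclohex‑1‑en‑1‑yl]carbonyl}‑5‑methoxy‑3,4‑dimethyl‑6‑(3‑methylbut‑2‑en‑1‑yl)‑2H‑chromen‑2‑one (target)
Conditions: Eu(fod)3 (10 mol %), CHCl3, 55 °C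
Reagents that add atoms: none
Why: Aromatic Claisen rearrangement ([3,3]) of the 1,1‑dimethylallyl aryl ether: C8 is blocked by the acyl group, so the allyl unit migrates with transposition to C6 as a prenyl group and tautomerisation frees the 7‑OH; mild neutral catalysis should avoid oxa‑Michael closure of the phenol onto the enone.

**Compound list**

1 | (E)‑pent‑3‑en‑1‑yne | C/C=C/C#C | starting material
2 | bis(pinacolato)diboron | CC1(C)OB(OC1(C)C)B1OC(C)(C)C(C)(C)O1 | starting material
3 | 2,2'‑[(1E,3E)‑penta‑1,3‑diene‑1,2‑diyl]bis(4,4,5,5‑tetramethyl‑1,3,2‑dioxaborolane) | C/C=C/C(B1OC(C)(C)C(C)(C)O1)=C/B1OC(C)(C)C(C)(C)O1 | intermediate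
4 | phenyl vinyl sulfone | C=CS(=O)(=O)c1ccccc1 | starting material
5 | acetaldehyde | CC=O | starting material
6 | rac‑2,2'‑[(1S,4S,5R)‑4‑methyl‑5‑(phenylsulfonyl)cyclohex‑2‑ene‑1,2‑diyl]bis(4,4,5,5‑tetramethyl‑1,3,2‑dioxaborolane); boryl, methyl and sulfonyl all cis, with its 5‑epimer | CC1(C)OB(OC1(C)C)C2=C[C@H](C)[C@H](S(=O)(=O)c3ccccc3)C[C@@H]2B4OC(C)(C)C(C)(C)O4 | intermediate
7 | rac O‑(pinacolboryl) ether of 8 | CC1(C)OB(OC1(C)C)C2=CC[C@@H](S(=O)(=O)c3ccccc3)[C@@H](C)[C@H]2[C@@H](C)OB4OC(C)(C)C(C)(C)O4 | intermediate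
8 | rac‑(1R)‑1‑[(1R,5R,6S)‑6‑methyl‑5‑(phenylsulfonyl)‑2‑(4,4,5,5‑tetramethyl‑1,3,2‑dioxaborolan‑2‑yl)cyclohex‑2‑en‑1‑yl]ethan‑1‑ol, with its 5‑epimer | CC1(C)OB(OC1(C)C)C2=CC[C@@H](S(=O)(=O)c3ccccc3)[C@@H](C)[C@H]2[C@@H](C)O | intermediate
9 | rac‑(1R)‑1‑[(1R,6R)‑6‑methyl‑2‑(4,4,5,5‑tetramethyl‑1,3,2‑dioxaborolan‑2‑yl)cyclohex‑2‑en‑1‑yl]ethan‑1‑ol | CC1(C)OB(OC1(C)C)C2=CCC[C@@H](C)[C@H]2[C@@H](C)O | intermediate
10 | rac‑(1R)‑1‑[(1S,6R)‑2‑iodo‑6‑methylcyclohex‑2‑en‑1‑yl]ethan‑1‑ol | IC1=CCC[C@@H](C)[C@H]1[C@@H](C)O | intermediate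
11 | (1R)‑1‑[(1S,6R)‑2‑iodo‑6‑methylcyclohex‑2‑en‑1‑yl]ethyl acetate | IC1=CCC[C@@H](C)[C@H]1[C@@H](C)OC(C)=O | intermediate
12 | (1R)‑1‑[(1S,6R)‑2‑iodo‑6‑methylcyclohex‑2‑en‑1‑yl]ethan‑1‑ol, single enantiomer | IC1=CCC[C@@H](C)[C@H]1[C@@H](C)O | intermediate
13 | 1‑[(1S,6R)‑2‑iodo‑6‑methylcyclohex‑2‑en‑1‑yl]ethan‑1‑one | IC1=CCC[C@@H](C)[C@H]1C(C)=O | intermediate
14 | (1S)‑1‑[(1S,6R)‑2‑iodo‑6‑methylcyclohex‑2‑en‑1‑yl]ethan‑1‑ol | IC1=CCC[C@@H](C)[C@H]1[C@H](C)O | intermediate
15 | 2,4,6‑trihydroxybenzaldehyde | O=Cc1c(O)cc(O)cc1O | starting material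
16 | 2,6‑dihydroxy‑4‑methoxybenzaldehyde | COc1cc(O)c(C=O)c(O)c1 | intermediate
17 | ethyl 2‑methyl‑3‑oxobutanoate | CCOC(=O)C(C)C(C)=O | starting material
18 | 7‑hydroxy‑5‑methoxy‑3,4‑dimethyl‑2‑oxo‑2H‑chromene‑8‑carbaldehyde | COc1cc(O)c(C=O)c2oc(=O)c(C)c(C)c12 | intermediate
19 | 3‑chloro‑3‑methylbut‑1‑yne | CC(C)(Cl)C#C | starting material
20 | 5‑methoxy‑3,4‑dimethyl‑7‑[(2‑methylbut‑3‑yn‑2‑yl)oxy]‑2‑oxo‑2H‑chromene‑8‑carbaldehyde | COc1cc(OC(C)(C)C#C)c(C=O)c2oc(=O)c(C)c(C)c12 | intermediate
21 | 5‑methoxy‑3,4‑dimethyl‑7‑[(2‑methylbut‑3‑en‑2‑yl)oxy]‑2‑oxo‑2H‑chromene‑8‑carbaldehyde | COc1cc(OC(C)(C)C=C)c(C=O)c2oc(=O)c(C)c(C)c12 | intermediate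
22 | 8‑{hydroxy[(5R,6R)‑6‑[(1S)‑1‑hydroxyethyl]‑5‑methylcyclohex‑1‑en‑1‑yl]methyl}‑5‑methoxy‑3,4‑dimethyl‑7‑[(2‑methylbut‑3‑en‑2‑yl)oxy]‑2H‑chromen‑2‑one, carbinol epimers | COc1cc(OC(C)(C)C=C)c(C(O)C2=CCC[C@@H](C)[C@H]2[C@H](C)O)c2oc(=O)c(C)c(C)c12 | intermediate
23 | 8‑{[(5R,6R)‑6‑[(1S)‑1‑hydroxyethyl]‑5‑methylcyclohex‑1‑en‑1‑yl]carbonyl}‑5‑methoxy‑3,4‑dimethyl‑7‑[(2‑methylbut‑3‑en‑2‑yl)oxy]‑2H‑chromen‑2‑one | COc1cc(OC(C)(C)C=C)c(C(=O)C2=CCC[C@@H](C)[C@H]2[C@H](C)O)c2oc(=O)c(C)c(C)c12 | intermediate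
24 | 7‑hydroxy‑8‑{[(5R,6R)‑6‑[(1S)‑1‑hydroxyethyl]‑5‑methylcyclohex‑1‑en‑1‑yl]carbonyl}‑5‑methoxy‑3,4‑dimethyl‑6‑(3‑methylbut‑2‑en‑1‑yl)‑2H‑chromen‑2‑one | COc1c(CC=C(C)C)c(O)c(C(=O)C2=CCC[C@@H](C)[C@H]2[C@H](C)O)c2oc(=O)c(C)c(C)c12 | target

**Step count and risks**

Total: 15 steps. Longest linear sequence: 11 steps (steps 1–8, then 13–15); the coumarin branch is steps 9–12.

Steps most likely to fail:

Step 2. The diboryl diene may dimerise or react too slowly at the temperature the sulfone needs, or the cycloaddition may take the reverse orientation and place the sulfonyl group on the allylic carbon. The fallback sets out from 3 and uses nitroethylene (freshly made from 2‑nitroethanol and phthalic anhydride) as a much more reactive and more strongly orienting two‑carbon partner in PhMe at 23 °C. This should give the nitro allylboronate cycloadduct F1 in the flask; acetaldehyde then gives the O‑boryl nitro ether F2 and, after aqueous work‑up, the nitro alcohol F3. Radical denitration (Bu3SnH, AIBN, PhMe, 110 °C) returns to 9.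

Step 13. Carbon–carbon bond formation between two hindered partners may be slow, with protodehalogenation of the alkenylchromium species, and the electron‑rich doubly activated carbinol may ionise and be trapped by the free hydroxyl as a cyclic ether. The fallback sets out from 14: silylation (TBSOTf, 2,6‑lutidine, CH2Cl2) gives the silyl ether F4; iodine–lithium exchange (t‑BuLi, Et2O, −78 °C) and addition to 21 give the mono‑silylated diol F5; Dess–Martin oxidation gives the silyl‑protected ketone F6; HF·pyridine in THF returns to 23.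

Step 10. The free aldehyde may condense under acid with the electron‑rich ring of a second molecule faster than the coumarin forms. The fallback sets out from 16: the aldehyde is masked as the dithiane F7 (propane‑1,3‑dithiol, BF3·OEt2), Pechmann condensation with 17 then gives the dithianyl coumarin F8, and alkylative hydrolysis (MeI, CaCO3, MeCN/H2O) returns to 18.

**Further compounds**

F1 | step 2 | rac‑2,2'‑[4‑methyl‑5‑nitrocyclohex‑2‑ene‑1,2‑diyl]bis(4,4,5,5‑tetramethyl‑1,3,2‑dioxaborolane), boryl, methyl and nitro all cis, with its 5‑epimer | CC1(C)OB(OC1(C)C)C2=C[C@H](C)[C@H]([N+](=O)[O-])C[C@@H]2B4OC(C)(C)C(C)(C)O4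
F2 | step 2 | rac O‑(pinacolboryl) ether of F3 | CC1(C)OB(OC1(C)C)C2=CC[C@@H]([N+](=O)[O-])[C@@H](C)[C@H]2[C@@H](C)OB4OC(C)(C)C(C)(C)O4
F3 | step 2 | rac‑1‑[6‑methyl‑5‑nitro‑2‑(4,4,5,5‑tetramethyl‑1,3,2‑dioxaborolan‑2‑yl)cyclohex‑2‑en‑1‑yl]ethan‑1‑ol, relative configuration as in 8 | CC1(C)OB(OC1(C)C)C2=CC[C@@H]([N+](=O)[O-])[C@@H](C)[C@H]2[C@@H](C)O
F4 | step 13 | tert‑butyl{(1S)‑1‑[(1S,6R)‑2‑iodo‑6‑methylcyclohex‑2‑en‑1‑yl]ethoxy}dimethylsilane | IC1=CCC[C@@H](C)[C@H]1[C@H](C)O[Si](C)(C)C(C)(C)C
F5 | step 13 | mono‑TBS ether (at C1') of diol 22, carbinol epimers | COc1cc(OC(C)(C)C=C)c(C(O)C2=CCC[C@@H](C)[C@H]2[C@H](C)O[Si](C)(C)C(C)(C)C)c2oc(=O)c(C)c(C)c12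
F6 | step 13 | TBS ether (at C1') of ketone 23 | COc1cc(OC(C)(C)C=C)c(C(=O)C2=CCC[C@@H](C)[C@H]2[C@H](C)O[Si](C)(C)C(C)(C)C)c2oc(=O)c(C)c(C)c12
F7 | step 10 | 2‑(1,3‑dithian‑2‑yl)‑5‑methoxybenzene‑1,3‑diol | COc1cc(O)c(C2SCCCS2)c(O)c1
F8 | step 10 | 8‑(1,3‑dithian‑2‑yl)‑7‑hydroxy‑5‑methoxy‑3,4‑dimethyl‑2H‑chromen‑2‑one | COc1cc(O)c(C3SCCCS3)c2oc(=O)c(C)c(C)c12
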